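## Analysis of the target

The backbone is numbered from the butyrate-bearing carbon: C1 to C6, O7, C8 to C16, O17, C18; methyl groups are named by the carbon that bears them. The target has four rings: a cyclohexenone (ring A, C9 to C14, C11=C12–C13=O), a tetrahydrofuran (C6, O7, C8, C9, C10) cis-fused to ring A, a nine-membered ether (oxonene: C1 to C6, O7, C8, C18, with a Z trisubstituted C3=C4 bond) bridging C6 and C8, and an oxepane (C8, C9, C14, C15, C16, O17, C18). There are eight stereocentres (C1, C6, C8, C9, C10, C14, C15, C18). 9-H, 10-H and 14-H lie on one face of ring A; the C5 and C18 arms are cis on the tetrahydrofuran, on the face away from ring A. O17 on C18 and the ester oxygen on C1 are related as in an anti addition to a Z C18=C1 alkene, and C15 is R. Sensitive groups are the butyrate, the enone (its α-carbon C14 can epimerise until the oxepane holds it), the tertiary ether at C18 and the medium-ring alkene. The hard parts are the four contiguous stereocentres C6, C8, C9 and C10, the nine-membered ring, and telling several alkenes apart during oxidation. The strategy rests on one feature: the tetrahydrofuran with its cis fusion to ring A maps onto an aldehyde carbon (C8), the ring A diene C9=C10–C11=C12 and a 1,2-diol arm whose carbinol carbon C6 becomes a ring carbon.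

## Retrosynthetic reasoning

**Oxonene, C3=C4.** The only C=C bond of the nine-membered ring is cut first: 40 comes from diene 39 by ring-closing metathesis. Both termini are simple arms (methallyl on C6, allyl on C1), the ring forces the Z geometry, and the tetrahydrofuran and oxepane hold the arms close.

**C13 ketone.** 39 goes back to 38 by allylic C–H oxidation. Placed before the metathesis, C11=C12 is the only trisubstituted alkene; placed after oxepane closure, C14 cannot epimerise.

**Ester and allyl group on C1.** 38 comes from alcohol 37 by acylation of its only hydroxyl. 37 comes from aldehyde 36 by one-carbon olefination, and 36 from diol 35 by oxidation of the primary C3 alcohol. C3 therefore starts as an oxygenated carbon, which is used below.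

**Oxepane, C16–O17.** Diol 35 comes from cyclic carbonate 34, and 34 from diol 32 through primary triflate 33. The tertiary C18 hydroxyl attacks a primary carbon, so no stereocentre is touched; the reverse polarity would need substitution at the quaternary C18.

**C18–O and C1–O.** Carbonate 32 comes from epoxide 29 through bis-carbonate 30 and intermediate 31; 29 comes from Z alkene 28. The target needs the two oxygens anti across the Z alkene. A syn dihydroxylation would give the C1 epimer, and an osmium reagent could not tell this hindered allylic-ether alkene from the methallyl group. A hydroxyl-directed epoxidation is selective for C18=C1, and a carbonate on the C3 oxygen then opens the epoxide at C1 with inversion. For this reason the aldehyde partner carries a silyloxyethyl arm rather than an allyl arm.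

**C10–H.** 28 comes from 27 by desilylation, and 27 from aldehyde 26 by loss of the formyl group with retention.

**Tetrahydrofuran (key step).** 26 is cut at O7–C8, C8–C9 and C6–C10 into dienyl diol 24 and Z enal 21. Forward, an oxocarbenium ion at C8 is attacked by C9, and C6 shifts from the carbinol carbon to C10. One ring, three bonds and three stereocentres are formed from two fragments.

**Dienyl diol.** 24 comes from 23 by desilylation. 23 is cut between C10 and the carbinol carbon into dienyl iodide 8 (through dienyllithium 22) and aldehyde 13. The carbinol configuration is irrelevant because that carbon becomes the formyl group.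

**Ring A fragment.** 8 goes back through stannane 7 and triflate 6 to alcohol 5, which is taken from epimer mixture 4 made from triflate 2 and (S)-carvone 1. Carvone supplies C9 to C14 with the C11 methyl group, the C14 configuration and the three carbons C15, C16 and the C15 methyl group.

**Small fragments.** 13 comes from 12 and 11, made from (R)-glycidol 9 and Grignard reagent 10; glycidol supplies the C6 configuration. 21 comes from 20 and 19, made from aldehyde 17 and phosphonate 18; 17 comes from 15 and but-3-en-1-ol 14.

## Alternatives that were turned down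

**Alternative 1:** Intramolecular Diels–Alder across a preformed nine-membered ether. Ring A is cut at C9–C10 and C13–C14. Triene A1 (an oxonene with a 1-silyloxy-3-methylbutadiene on C6 and a Z enoate on C8) should cyclise on warming to tricycle A2, closing ring A and the five-membered ring together.
- For: the C13 oxygen arrives with the diene, so no late C–H oxidation is needed. The C1 and C18 oxygens are set on an open chain before any ring exists. The medium ring is closed early on a flexible diene. On these three points it is stronger than the chosen route.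
- Against: A1 needs a long linear sequence. The facial and endo/exo outcome depends on the conformation of the nine-membered tether. A2 has an ester on C14, so C15, C16 and the C15 stereocentre must still be built. The C13 silyl ether must still be turned into the enone. The Z enoate can isomerise on heating.
- Comparison: the chosen route is convergent (three chiral-pool pieces) and makes the tetrahydrofuran with the C15 side chain already in place. It pays with later oxidation-state changes at C13 and C18/C1.

**Alternative 2:** Oxepane by Baeyer–Villiger expansion. The O17–C18 bond is cut. Dione A3 (a cyclohexanone made of C8, C9, C14, C15, C16, C18) should give seven-membered lactone A4 with buffered peracid, the quaternary C18 migrating with retention.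
- For: regio- and stereochemistry of this oxidation are highly predictable, and the conjugated C13 ketone should not compete. For the O17–C18 bond alone this is more certain than any single step of the chosen route.
- Against: it solves the easiest ring. A3 must already contain the tetrahydrofuran with four stereocentres and a quaternary C18 inside a fully substituted cyclohexanone, with no short route in sight. The C16 lactone carbonyl must then be reduced to CH2 beside the enone. The oxonene and the C1 oxygen are still missing in A4.
- Comparison: the chosen route forms C16–O17 by a plain etherification without redox steps and builds the hard bicyclic core first.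

**Alternative 3:** Chiral butenolide Diels–Alder. Ring A is cut at C9–C14 and C10–C11. (S)-Butenolide A5 and silyloxy diene A6 should give cis-fused lactone A7.
- For: it is convergent, the butenolide reacts anti to its C8 substituent, the C13 oxygen is built in as a silyl enol ether, and C15 comes from a defined building block. The last point is better than the resolution used here.
- Against: in A7 the future tetrahydrofuran is a lactone. C6 is a carbonyl and C8 carries only a CH2O group, so the C6 arm, the quaternary C18 and C1 must all be added later with stereocontrol. C11 is sp3 with a methyl stereocentre, so the enone needs a later dehydrogenation. A 1,4-disubstituted 2-silyloxy diene gives weak regiocontrol, and butenolides are sluggish toward a hindered Z,E diene.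
- Comparison: the chosen cascade sets all four tetrahydrofuran stereocentres with both arms already attached.

Key step: step 17

Assumption: the carbinol carbon next to the diene in 23 and 24 is drawn as the Felkin (anti) epimer expected to predominate; the syn epimer is carried along, since this centre becomes the formyl carbon in step 17 and is lost in step 18.
Assumption: 4 is the mixture of both C15 epimers and is drawn without configuration at C15.

## Route

Step 1
Reactants: 1 (S)-carvone
Product: 2 dienyl triflate, 6-methyl-3-(prop-1-en-2-yl)cyclohexa-1,5-dien-1-yl trifluoromethanesulfonate (ring stereocentre, the later C14, unchanged)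
Conditions: LiN(i-Pr)2, THF, −78 °C; then PhNTf2, −78 → 0 °C
Reagents that add atoms: N-phenylbis(trifluoromethanesulfonimide), O=S(=O)(N(c1ccccc1)S(=O)(=O)C(F)(F)F)C(F)(F)F
Why: Kinetic deprotonation at the α′ CH2 gives the cross-conjugated dienolate, which is sulfonylated on oxygen (enol triflate formation); no stereocentre is touched.

Step 2
Reactants: 2
Product: 4 primary alcohol from anti-Markovnikov hydration of the isopropenyl group (both C15 epimers), via alkylborane 3 (not isolated)
Conditions: 9-BBN, THF, 0 °C → rt; then aq. NaOAc, 30% H2O2, 0 °C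
Reagents that add atoms: 9-borabicyclo[3.3.1]nonane, B1C2CCCC1CCC2 (boron of 3 only); hydrogen peroxide, OO
Why: Hydroboration–oxidation; the bulky borane should take the unhindered 1,1-disubstituted alkene and leave the electron-poor dienyl triflate, and buffered peroxide spares the triflate. The two flanks of the ring stereocentre are alike, so no useful induction at C15 is expected and both epimers go on to step 3.

Step 3
Reactants: 4
Product: 5 (15R) alcohol, recovered unacylated
Conditions: lipase PS (Burkholderia cepacia, immobilised), vinyl acetate, t-BuOMe, rt, run past half conversion; chromatography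
Reagents that add atoms: none
Why: Lipase-catalysed kinetic acylation of epimeric 2-methyl-substituted primary alcohols; by the empirical preference of this lipase the 15S epimer should be acetylated faster, so the 15R alcohol remains and C15 is fixed by separation from the acetate.

Step 4
Reactants: 5
Product: 6 tert-butyldiphenylsilyl ether of 5
Conditions: t-BuPh2SiCl, imidazole, DMF, rt
Reagents that add atoms: tert-butyl(chloro)diphenylsilane, CC(C)(C)[Si](Cl)(c1ccccc1)c1ccccc1
Why: Standard silylation of a primary alcohol; this ether has to survive organolithium, acid and light in the following steps.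

Step 5
Reactants: 6
Product: 7 dienyl trimethylstannane (SnMe3 in place of the triflate group)
Conditions: Me6Sn2, Pd(PPh3)4 (5 mol%), LiCl, THF, 65 °C
Reagents that add atoms: hexamethylditin, C[Sn](C)(C)[Sn](C)(C)C
Why: Palladium-catalysed stannylation of an enol triflate (Stille-type coupling with a distannane); the diene geometry is fixed by the ring.

Step 6
Reactants: 7
Product: 8 dienyl iodide (iodine on C10 of the ring A diene C9=C10–C11=C12)
Conditions: I2, CH2Cl2, 0 °C
Reagents that add atoms: iodine, II
Why: Iododestannylation at the sp2 carbon is fast and site-specific, and gives the iodide needed for a clean lithium–halogen exchange.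

Step 7
Reactants: 9 (R)-glycidol; 10 isopropenylmagnesium bromide
Product: 11 (S)-4-methylpent-4-ene-1,2-diol
Conditions: 10 (3 equiv), CuI (10 mol%), THF, −30 → 0 °C; aq. NH4Cl
Reagents that add atoms: none
Why: Copper-catalysed Grignard opening of the epoxide at its terminal carbon. The first equivalent only deprotonates the hydroxyl. The stereocentre (the later C6) is not attacked, and a Payne shift of glycidol alkoxide returns the same enantiomer.

Step 8
Reactants: 11
Product: 12 bis(triethylsilyl) ether of 11
Conditions: Et3SiCl, imidazole, CH2Cl2, 0 °C → rt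
Reagents that add atoms: chlorotriethylsilane, CC[Si](Cl)(CC)CC
Why: Exhaustive silylation; it sets up the selective oxidation of the primary position in step 9.

Step 9
Reactants: 12
Product: 13 (S)-4-methyl-2-(triethylsilyloxy)pent-4-enal
Conditions: (COCl)2, DMSO, CH2Cl2, −78 → −30 °C; then Et3N, −78 °C → rt
Reagents that add atoms: none
Why: Swern conditions cleave and oxidise a primary triethylsilyl ether directly to the aldehyde while the secondary silyl ether stays; the α-stereocentre should hold if the aldehyde is used at once.

Step 10
Reactants: 14 but-3-en-1-ol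
Product: 15 (but-3-en-1-yloxy)triisopropylsilane
Conditions: i-Pr3SiCl, imidazole, CH2Cl2, rt
Reagents that add atoms: chlorotriisopropylsilane, CC(C)[Si](Cl)(C(C)C)C(C)C
Why: Standard silylation; the triisopropylsilyl ether is chosen because it must survive the acids of step 17.

Step 11
Reactants: 15
Product: 17 3-(triisopropylsilyloxy)propanal, via ozonide 16 (not isolated)
Conditions: O3, CH2Cl2, −78 °C; then PPh3, −78 °C → rt
Reagents that add atoms: ozone, [O-][O+]=O
Why: Ozonolysis with reductive work-up cleaves the terminal alkene to the aldehyde.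

Step 12
Reactants: 17; 18 ethyl 2-[bis(2,2,2-trifluoroethoxy)phosphoryl]propanoate
Product: 19 ethyl (Z)-2-methyl-5-(triisopropylsilyloxy)pent-2-enoate
Conditions: 18, KN(SiMe3)2, 18-crown-6, THF, −78 °C; then 17
Reagents that add atoms: none
Why: Still–Gennari olefination; the electron-poor phosphonate with a dissociated potassium counter-ion eliminates under kinetic control and should give the Z trisubstituted enoate.

Step 13
Reactants: 19
Product: 20 (Z)-2-methyl-5-(triisopropylsilyloxy)pent-2-en-1-ol
Conditions: i-Bu2AlH, CH2Cl2, −78 °C; aq. KNaC4H4O6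
Reagents that add atoms: none
Why: 1,2-Reduction of the enoate to the allylic alcohol without touching the alkene geometry.

Step 14
Reactants: 20
Product: 21 (Z)-2-methyl-5-(triisopropylsilyloxy)pent-2-enal
Conditions: TEMPO (10 mol%), PhI(OAc)2, CH2Cl2, rt
Reagents that add atoms: none
Why: Oxoammonium oxidation of an allylic alcohol under near-neutral conditions, chosen to avoid Z to E isomerisation of the enal.

Step 15
Reactants: 8; 13
Product: 23 coupling product (C6 triethylsilyl ether, free carbinol next to the diene, anti), via dienyllithium 22 (not isolated)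
Conditions: 8, t-BuLi (2.1 equiv), Et2O, −78 °C; then 13, −78 °C; aq. NH4Cl
Reagents that add atoms: tert-butyllithium, [Li]C(C)(C)C (lithium of 22 only)
Why: Lithium–iodine exchange and 1,2-addition to the α-silyloxy aldehyde. Felkin–Anh control should favour the anti carbinol. Its configuration, and any silyl shift between the two oxygens, is of no consequence.

Step 16
Reactants: 23
Product: 24 ring A dienyl diol (C6 S, carbinol mainly R)
Conditions: HF·pyridine, pyridine, THF, 0 °C
Reagents that add atoms: none
Why: Buffered fluoride removes the labile secondary triethylsilyl ether and leaves the primary tert-butyldiphenylsilyl ether; buffering protects the doubly allylic carbinol from ionisation.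

Step 17
Reactants: 24; 21
Product: 26 C10-formyl hexahydroisobenzofuran (methallyl arm on C6, Z alkenyl arm on C8, cis ring fusion), via dioxolane acetal 25 (not isolated)
Conditions: 21 (1.3 equiv), p-TsOH·H2O (5 mol%), MgSO4, CH2Cl2, −20 °C; then SnCl4 (20 mol%), −20 °C → rt
Reagents that add atoms: none
Why: Acid-catalysed acetalisation joins the aldehyde carbon C8 to both diol oxygens (25); SnCl4 then opens the acetal at the oxygen of the doubly allylic carbinol, which leaves as a tin alkoxide, and gives an (E)-oxocarbenium ion on O7. Diene carbon C9 adds to C8 in a chair-like six-membered Prins closure (6-endo with respect to C9=C10), leaving an allyl cation over C10 to C12. The C6–carbinol bond then shifts to C10 (pinacol-type 1,2-shift pushed by the alkoxide), which contracts the six-membered ring to the tetrahydrofuran and turns the carbinol carbon into the C10 formyl group; the closest known reaction type is the Prins–pinacol condensation–rearrangement of allylic 1,2-diols with aldehydes to 3-acyltetrahydrofurans. The tetrahydrofuran is thus closed by 6-endo cyclisation followed by suprafacial ring contraction, not by a direct five-ring closure. C8: the alkenyl group sits equatorial in the chair, cis to the equatorial C5 arm on C6 across O7; C9: the chair fixed by the C6 stereocentre selects the diene face and places 8-H and 9-H trans; C10: C6 migrates to the face that already carries the new C8–C9 bond, giving the cis fusion with the formyl group on the other face. The step needs attack on the diene face that also carries the C14 side chain; the C6 centre should enforce this through the all-equatorial chair, and this is where tether and substrate control could be mismatched. Both carbinol epimers of 24 should converge because that centre becomes sp2, the Z geometry of 21 is not involved, and the silyl ethers and the methallyl alkene are spectators at low temperature.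

Step 18
Reactants: 26
Product: 27 decarbonylated hexahydroisobenzofuran (10-H cis to 9-H, C11=C12 retained)
Conditions: hν (medium-pressure Hg lamp, Pyrex), degassed 1,4-dioxane, rt
Reagents that add atoms: none
Why: Norrish α-cleavage of the β,γ-unsaturated aldehyde gives a formyl/allyl radical pair; in-cage hydrogen transfer to C10 on the face the formyl group left should give retention (photodecarbonylation of β,γ-unsaturated aldehydes).

Step 19
Reactants: 27
Product: 28 diol with free primary hydroxyls on C3 and C16
Conditions: Bu4NF, THF, rt
Reagents that add atoms: none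
Why: Fluoride removes both silyl ethers; the C3 hydroxyl is now homoallylic to the Z C18=C1 alkene, and the C16 hydroxyl has no alkene within reach.

Step 20
Reactants: 28
Product: 29 C18,C1-epoxy diol
Conditions: Al(OtBu)3, t-BuOOH (in decane), toluene, −20 → 0 °C
Reagents that add atoms: tert-butyl hydroperoxide, CC(C)(C)OO
Why: Hydroxyl-directed epoxidation of a homoallylic alcohol by an aluminium peroxide; undirected alkenes (C11=C12, methallyl) should not react. Allylic 1,3-strain in the Z alkene holds 8-H in the alkene plane, so the oxidant should enter anti to C9. This sets C18 as in the target and C1 with the configuration that step 22 inverts.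

Step 21
Reactants: 29
Product: 30 bis(tert-butyl carbonate) of 29 (on O3 and O16)
Conditions: Boc2O, DMAP (20 mol%), MeCN, rt
Reagents that add atoms: di-tert-butyl dicarbonate, CC(C)(C)OC(=O)OC(=O)OC(C)(C)C
Why: DMAP-catalysed carbonate formation on both primary alcohols; it places a nucleophilic carbonyl oxygen four atoms from C1.

Step 22
Reactants: 30
Product: 32 six-membered cyclic carbonate on O1 and O3 with free C16 and C18 hydroxyls, via cyclic carbonate 31 (not isolated)
Conditions: BF3·OEt2, CH2Cl2, −40 → 0 °C; aq. NaHCO3
Reagents that add atoms: none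
Why: The carbonate carbonyl oxygen should open the Lewis acid-activated epoxide at C1 in a 6-exo SN2 attack with inversion, then lose isobutene (tert-butyl carbonate participation in epoxide opening). Ionisation at tertiary C18 is disfavoured by the adjacent C8–O7 bond, so the C18–O bond is retained. C1 and C18 now have the target configuration, and the remote tert-butyl carbonate in 31 is cleaved by the same Lewis acid.

Step 23
Reactants: 32
Product: 34 tricyclic ether (oxepane closed, C18–O17–C16) with the C1/C3 cyclic carbonate, via primary triflate 33 (not isolated)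
Conditions: Tf2O, 2,6-lutidine, CH2Cl2, −78 → 0 °C
Reagents that add atoms: trifluoromethanesulfonic anhydride, O=S(=O)(OS(=O)(=O)C(F)(F)F)C(F)(F)F (sulfonyl group of 33 only)
Why: The primary hydroxyl is triflated selectively and displaced by the tertiary C18 hydroxyl (7-exo-tet Williamson-type etherification); no stereocentre is involved, and the ring later holds C14 against epimerisation.

Step 24
Reactants: 34
Product: 35 diol (secondary C1 hydroxyl, primary C3 hydroxyl)
Conditions: K2CO3, MeOH, rt
Reagents that add atoms: none
Why: Methanolysis of the strained six-membered cyclic carbonate; ethers and alkenes are inert.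

Step 25
Reactants: 35
Product: 36 β-hydroxy aldehyde (aldehyde at C3)
Conditions: TEMPO (10 mol%), PhI(OAc)2, CH2Cl2, rt
Reagents that add atoms: none
Why: Oxoammonium oxidation is selective for the primary over the hindered secondary alcohol; with O17 already an ether no lactol can form, and the aldehyde is used crude.

Step 26
Reactants: 36
Product: 37 homoallylic alcohol (allyl group on C1)
Conditions: Ph3PCH3Br, KN(SiMe3)2, THF, 0 °C; then 36, −78 → 0 °C
Reagents that add atoms: methyltriphenylphosphonium bromide, C[P+](c1ccccc1)(c1ccccc1)c1ccccc1.[Br-]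
Why: Wittig methylenation; excess ylide is used because the free hydroxyl consumes one equivalent, and the low temperature limits retro-aldol or elimination of the β-alkoxide.

Step 27
Reactants: 37
Product: 38 C1 butyrate
Conditions: (n-PrCO)2O, DMAP, Et3N, CH2Cl2, rt
Reagents that add atoms: butyric anhydride, CCCC(=O)OC(=O)CCC
Why: DMAP-catalysed acylation of the only hydroxyl, with retention at C1.

Step 28
Reactants: 38
Product: 39 enone (C13 ketone conjugated with C11=C12)
Conditions: Rh2(cap)4 (1 mol%), aq. t-BuOOH, K2CO3, CH2Cl2, rt
Reagents that add atoms: tert-butyl hydroperoxide, CC(C)(C)OO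
Why: Dirhodium caprolactamate-catalysed allylic oxidation by tert-butylperoxyl radicals. C13 is the only allylic CH2 on the only trisubstituted alkene. The allylic CH2 groups of the allyl and methallyl arms sit on terminal alkenes next to oxygenated carbons and should react more slowly.

Step 29
Reactants: 39
Product: 40 target
Conditions: second-generation Grubbs catalyst RuCl2(=CHPh)(PCy3)(H2IMes) (10 mol%), CH2Cl2 (high dilution), 40 °C
Reagents that add atoms: none
Why: Ring-closing metathesis between the allyl and methallyl groups. The catalyst loads on the monosubstituted alkene and closes onto the 1,1-disubstituted one. The Z geometry is forced by the ring, the two arms are cis on the tetrahydrofuran, and C18 is held by the oxepane.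

## Compound list

1 | (S)-carvone | CC1=CC[C@@H](CC1=O)C(C)=C | starting material
2 | dienyl triflate of carvone | CC1=CC[C@@H](C=C1OS(=O)(=O)C(F)(F)F)C(C)=C | intermediate
3 | B-alkyl-9-borabicyclononane from the isopropenyl group of 2 (C15 epimers) | CC1=CC[C@@H](C=C1OS(=O)(=O)C(F)(F)F)C(C)CB2C3CCCC2CCC3 | intermediate (not isolated)
4 | 2-[4-methyl-3-(triflyloxy)cyclohexa-2,4-dien-1-yl]propan-1-ol, both C15 epimers | CC1=CC[C@@H](C=C1OS(=O)(=O)C(F)(F)F)C(C)CO | intermediate
5 | (15R) epimer of 4 | CC1=CC[C@@H](C=C1OS(=O)(=O)C(F)(F)F)[C@@H](C)CO | intermediate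
6 | tert-butyldiphenylsilyl ether of 5 | CC1=CC[C@@H](C=C1OS(=O)(=O)C(F)(F)F)[C@@H](C)CO[Si](c2ccccc2)(c2ccccc2)C(C)(C)C | intermediate
7 | dienyl trimethylstannane | CC1=CC[C@@H](C=C1[Sn](C)(C)C)[C@@H](C)CO[Si](c2ccccc2)(c2ccccc2)C(C)(C)C | intermediate
8 | dienyl iodide (ring A fragment) | CC1=CC[C@@H](C=C1I)[C@@H](C)CO[Si](c2ccccc2)(c2ccccc2)C(C)(C)C | intermediate
9 | (R)-glycidol | OC[C@@H]1CO1 | starting material
10 | isopropenylmagnesium bromide | C=C(C)[Mg]Br | starting material
11 | (S)-4-methylpent-4-ene-1,2-diol | C=C(C)C[C@H](O)CO | intermediate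
12 | bis(triethylsilyl) ether of 11 | C=C(C)C[C@H](O[Si](CC)(CC)CC)CO[Si](CC)(CC)CC | intermediate
13 | (S)-4-methyl-2-(triethylsilyloxy)pent-4-enal | C=C(C)C[C@H](O[Si](CC)(CC)CC)C=O | intermediate
14 | but-3-en-1-ol | C=CCCO | starting material
15 | (but-3-en-1-yloxy)triisopropylsilane | C=CCCO[Si](C(C)C)(C(C)C)C(C)C | intermediate
16 | secondary ozonide of 15 (3-substituted 1,2,4-trioxolane) | C1OC(CCO[Si](C(C)C)(C(C)C)C(C)C)OO1 | intermediate (not isolated)
17 | 3-(triisopropylsilyloxy)propanal | O=CCCO[Si](C(C)C)(C(C)C)C(C)C | intermediate
18 | ethyl 2-[bis(2,2,2-trifluoroethoxy)phosphoryl]propanoate | CCOC(=O)C(C)P(=O)(OCC(F)(F)F)OCC(F)(F)F | starting material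
19 | ethyl (Z)-2-methyl-5-(triisopropylsilyloxy)pent-2-enoate | CCOC(=O)/C(C)=C\CCO[Si](C(C)C)(C(C)C)C(C)C | intermediate
20 | (Z)-2-methyl-5-(triisopropylsilyloxy)pent-2-en-1-ol | OC/C(C)=C\CCO[Si](C(C)C)(C(C)C)C(C)C | intermediate
21 | (Z)-2-methyl-5-(triisopropylsilyloxy)pent-2-enal | O=C/C(C)=C\CCO[Si](C(C)C)(C(C)C)C(C)C | intermediate
22 | dienyllithium from 8 | [Li]C1=C[C@@H]([C@@H](C)CO[Si](c2ccccc2)(c2ccccc2)C(C)(C)C)CC=C1C | intermediate (not isolated)
23 | coupling product, C6 triethylsilyl ether, anti carbinol | C=C(C)C[C@H](O[Si](CC)(CC)CC)[C@H](O)C1=C[C@@H]([C@@H](C)CO[Si](c2ccccc2)(c2ccccc2)C(C)(C)C)CC=C1C | intermediate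
24 | ring A dienyl diol (key-step precursor; anti epimer drawn) | C=C(C)C[C@H](O)[C@H](O)C1=C[C@@H]([C@@H](C)CO[Si](c2ccccc2)(c2ccccc2)C(C)(C)C)CC=C1C | intermediate
25 | 2-alkenyl-1,3-dioxolane from 24 and 21 (acetal carbon as a mixture) | C=C(C)C[C@@H]1OC(/C(C)=C\CCO[Si](C(C)C)(C(C)C)C(C)C)O[C@@H]1C2=C[C@@H]([C@@H](C)CO[Si](c3ccccc3)(c3ccccc3)C(C)(C)C)CC=C2C | intermediate (not isolated)
26 | C10-formyl hexahydroisobenzofuran (key-step product) | C=C(C)C[C@@H]1O[C@H](/C(C)=C\CCO[Si](C(C)C)(C(C)C)C(C)C)[C@@H]2[C@@]1(C=O)C(C)=CC[C@@H]2[C@@H](C)CO[Si](c3ccccc3)(c3ccccc3)C(C)(C)C | intermediate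
27 | decarbonylated hexahydroisobenzofuran (10-H) | C=C(C)C[C@@H]1O[C@H](/C(C)=C\CCO[Si](C(C)C)(C(C)C)C(C)C)[C@@H]2[C@H]1C(C)=CC[C@@H]2[C@@H](C)CO[Si](c3ccccc3)(c3ccccc3)C(C)(C)C | intermediate
28 | C3,C16-diol with Z C18=C1 alkene | C=C(C)C[C@@H]1O[C@H](/C(C)=C\CCO)[C@@H]2[C@H]1C(C)=CC[C@@H]2[C@@H](C)CO | intermediate
29 | C18,C1-epoxy diol | C=C(C)C[C@@H]1O[C@H]([C@@]3(C)O[C@H]3CCO)[C@@H]2[C@H]1C(C)=CC[C@@H]2[C@@H](C)CO | intermediate
30 | bis(tert-butyl carbonate) of 29 | C=C(C)C[C@@H]1O[C@H]([C@@]3(C)O[C@H]3CCOC(=O)OC(C)(C)C)[C@@H]2[C@H]1C(C)=CC[C@@H]2[C@@H](C)COC(=O)OC(C)(C)C | intermediate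
31 | C1/C3 cyclic carbonate, C18 hydroxyl, C16 tert-butyl carbonate | C=C(C)C[C@@H]1O[C@H]([C@@](C)(O)[C@H]3CCOC(=O)O3)[C@@H]2[C@H]1C(C)=CC[C@@H]2[C@@H](C)COC(=O)OC(C)(C)C | intermediate (not isolated)
32 | C1/C3 cyclic carbonate with free C16 and C18 hydroxyls | C=C(C)C[C@@H]1O[C@H]([C@@](C)(O)[C@H]3CCOC(=O)O3)[C@@H]2[C@H]1C(C)=CC[C@@H]2[C@@H](C)CO | intermediate
33 | C16 triflate of 32 | C=C(C)C[C@@H]1O[C@H]([C@@](C)(O)[C@H]3CCOC(=O)O3)[C@@H]2[C@H]1C(C)=CC[C@@H]2[C@@H](C)COS(=O)(=O)C(F)(F)F | intermediate (not isolated)
34 | oxepane-fused tricycle with C1/C3 cyclic carbonate | C=C(C)C[C@@H]1O[C@H]2[C@@H]3[C@H]1C(C)=CC[C@@H]3[C@@H](C)CO[C@@]2(C)[C@H]4CCOC(=O)O4 | intermediate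
35 | C1,C3-diol | C=C(C)C[C@@H]1O[C@H]2[C@@H]3[C@H]1C(C)=CC[C@@H]3[C@@H](C)CO[C@@]2(C)[C@H](O)CCO | intermediate
36 | β-hydroxy aldehyde (C3 aldehyde) | C=C(C)C[C@@H]1O[C@H]2[C@@H]3[C@H]1C(C)=CC[C@@H]3[C@@H](C)CO[C@@]2(C)[C@H](O)CC=O | intermediate
37 | homoallylic alcohol (allyl on C1) | C=C(C)C[C@@H]1O[C@H]2[C@@H]3[C@H]1C(C)=CC[C@@H]3[C@@H](C)CO[C@@]2(C)[C@H](O)CC=C | intermediate
38 | C1 butyrate | C=C(C)C[C@@H]1O[C@H]2[C@@H]3[C@H]1C(C)=CC[C@@H]3[C@@H](C)CO[C@@]2(C)[C@H](OC(=O)CCC)CC=C | intermediate
39 | C13 enone, metathesis precursor | C=C(C)C[C@@H]1O[C@H]2[C@@H]3[C@H]1C(C)=CC(=O)[C@@H]3[C@@H](C)CO[C@@]2(C)[C@H](OC(=O)CCC)CC=C | intermediate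
40 | CNP0271677.1 | CCCC(=O)O[C@@H]1C/C=C(/C)C[C@@H]2O[C@H]3[C@@H]4[C@H]2C(C)=CC(=O)[C@@H]4[C@@H](C)CO[C@@]13C | target

## Step count and least certain steps

Total: 29 steps. Longest linear sequence: 21 steps (steps 1 to 6 and 15 to 29).

**Step 17 (key step).** Most likely to go wrong: the Brønsted acid may ionise the doubly allylic carbinol of 24 or isomerise the Z enal before the acetal has formed. Facial selectivity at the diene may be lower than wanted because the C14 side chain lies on the face the oxocarbenium ion has to approach. The allyl cation may lose a proton instead of accepting the 1,2-shift.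
Fallback: it sets out from 24. TMSOTf and Et3N give the bis(trimethylsilyl) ether F1. F1 and 21 with catalytic TMSOTf at −78 °C (aprotic acetalisation of a bis-silyl ether with an aldehyde) give acetal 25 as an isolated compound without protic acid or water. SnCl4 then runs the rearrangement alone, and the route is rejoined at 26.

**Step 3 (with step 2).** Most likely to go wrong: poor discrimination between the C15 epimers by the lipase. The stereocentre is one carbon away from the acylated oxygen and its two larger groups differ little, so the recovered alcohol may stay a mixture.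
Fallback: it sets out from 2. Copper hydride-catalysed enantioselective hydroboration of the 1,1-disubstituted alkene (CuCl, DTBM-SEGPHOS in the enantiomer that gives 15S, KOtBu, pinacolborane) gives the pinacol boronate F2 under catalyst control. Oxidation with NaBO3 returns to 5.

**Step 22.** Most likely to go wrong: opening of the epoxide at the wrong carbon. The Lewis acid may ionise the tertiary C18–O bond, leading to attack at C18 or a hydride shift, and the remote tert-butyl carbonate may be cleaved incompletely.
Fallback: it sets out from 29. Under CO2 (1 atm) with Cs2CO3 in DMF the C3 alkoxide is carboxylated reversibly, and the alkyl carbonate anion opens the epoxide at C1 by SN2 (base-mediated carboxylative cyclisation of epoxy alcohols). No cation is involved, and 32 is reached directly.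

**Step 28.** Most likely to go wrong: unselective hydrogen abstraction in a triene, at C10–H or at the allylic CH2 groups of the two arms, or over-oxidation.
Fallback: it sets out from 38 and places the oxygen by polar steps. mCPBA should epoxidise the only trisubstituted alkene to the 11,12-epoxide F3. PhSeSePh with NaBH4 opens it at the secondary C12 to the hydroxy selenide F4. H2O2 gives the selenoxide F5, which eliminates away from the carbinol to the tertiary allylic alcohol F6. Pyridinium chlorochromate, [C5H5NH][CrO3Cl], then effects the oxidative 1,3-transposition (Babler–Dauben) to 39.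

**Step 29.** Most likely to go wrong: intermolecular metathesis at the unhindered allyl terminus may outrun closure onto the 1,1-disubstituted alkene within the rigid tetracyclic frame, giving dimers and oligomers.
Fallback: it sets out from 32 and closes the nine-membered ring before the oxepane and the ketone exist, on a diene that can still rotate about C8–C18.
- t-BuMe2SiCl and imidazole protect C16 to give the silyl ether F7.
- K2CO3 in MeOH gives the triol F8.
- TEMPO with PhI(OAc)2 oxidises the primary alcohol, which closes onto the C18 hydroxyl to give the hydroxy γ-lactone F9.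
- i-Bu2AlH gives the lactol F10.
- Ph3P=CH2 gives the allyl diol F11.
- Butyric anhydride with DMAP acylates the secondary hydroxyl to give F12.
- Ring-closing metathesis with the second-generation Grubbs catalyst gives the oxonene F13.
- HF·pyridine frees the C16 alcohol F14.
- Tf2O with 2,6-lutidine closes the oxepane through the triflate F15 to give the 13-deoxo tetracycle F16.
- Allylic oxidation as in step 28 gives 40.

## Further compounds

F1 | step 17 | bis(trimethylsilyl) ether of 24 | C=C(C)C[C@H](O[Si](C)(C)C)[C@H](O[Si](C)(C)C)C1=C[C@@H]([C@@H](C)CO[Si](c2ccccc2)(c2ccccc2)C(C)(C)C)CC=C1C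
F2 | step 3 | (15S) pinacol boronate from 2 | CC1=CC[C@@H](C=C1OS(=O)(=O)C(F)(F)F)[C@@H](C)CB2OC(C)(C)C(C)(C)O2
F0 | step 22 | none | none
F3 | step 28 | 11,12-epoxide of 38 (epoxide face not specified) | C=C(C)C[C@@H]1O[C@H]2[C@@H]3[C@H]1C4(C)OC4C[C@@H]3[C@@H](C)CO[C@@]2(C)[C@H](OC(=O)CCC)CC=C
F4 | step 28 | 11-hydroxy-12-phenylselanyl compound | C=C(C)C[C@@H]1O[C@H]2[C@@H]3[C@H]1C(C)(O)C([Se]c4ccccc4)C[C@@H]3[C@@H](C)CO[C@@]2(C)[C@H](OC(=O)CCC)CC=C
F5 | step 28 | selenoxide of F4 | C=C(C)C[C@@H]1O[C@H]2[C@@H]3[C@H]1C(C)(O)C([Se](=O)c4ccccc4)C[C@@H]3[C@@H](C)CO[C@@]2(C)[C@H](OC(=O)CCC)CC=C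
F6 | step 28 | tertiary allylic alcohol (11-hydroxy, C12=C13) | C=C(C)C[C@@H]1O[C@H]2[C@@H]3[C@H]1C(C)(O)C=C[C@@H]3[C@@H](C)CO[C@@]2(C)[C@H](OC(=O)CCC)CC=C
F7 | step 29 | C16 tert-butyldimethylsilyl ether of 32 | C=C(C)C[C@@H]1O[C@H]([C@@](C)(O)[C@H]3CCOC(=O)O3)[C@@H]2[C@H]1C(C)=CC[C@@H]2[C@@H](C)CO[Si](C)(C)C(C)(C)C
F8 | step 29 | C18,C1,C3-triol | C=C(C)C[C@@H]1O[C@H]([C@@](C)(O)[C@H](O)CCO)[C@@H]2[C@H]1C(C)=CC[C@@H]2[C@@H](C)CO[Si](C)(C)C(C)(C)C
F9 | step 29 | hydroxy γ-lactone (C3 carbonyl, O on C18) | C=C(C)C[C@@H]1O[C@H]([C@@]3(C)OC(=O)C[C@H]3O)[C@@H]2[C@H]1C(C)=CC[C@@H]2[C@@H](C)CO[Si](C)(C)C(C)(C)C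
F10 | step 29 | lactol of F9 | C=C(C)C[C@@H]1O[C@H]([C@@]3(C)OC(O)C[C@H]3O)[C@@H]2[C@H]1C(C)=CC[C@@H]2[C@@H](C)CO[Si](C)(C)C(C)(C)C
F11 | step 29 | allyl diol (C1 and C18 hydroxyls) | C=C(C)C[C@@H]1O[C@H]([C@@](C)(O)[C@H](O)CC=C)[C@@H]2[C@H]1C(C)=CC[C@@H]2[C@@H](C)CO[Si](C)(C)C(C)(C)C
F12 | step 29 | C1 butyrate of F11 | C=C(C)C[C@@H]1O[C@H]([C@@](C)(O)[C@H](OC(=O)CCC)CC=C)[C@@H]2[C@H]1C(C)=CC[C@@H]2[C@@H](C)CO[Si](C)(C)C(C)(C)C
F13 | step 29 | oxonene with free C18 hydroxyl and C16 silyl ether | CCCC(=O)O[C@@H]1C/C=C(/C)C[C@@H]2O[C@@H]([C@@H]3[C@H]2C(C)=CC[C@@H]3[C@@H](C)CO[Si](C)(C)C(C)(C)C)[C@@]1(C)O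
F14 | step 29 | oxonene C16,C18-diol | CCCC(=O)O[C@@H]1C/C=C(/C)C[C@@H]2O[C@@H]([C@@H]3[C@H]2C(C)=CC[C@@H]3[C@@H](C)CO)[C@@]1(C)O
F15 | step 29 | C16 triflate of F14 | CCCC(=O)O[C@@H]1C/C=C(/C)C[C@@H]2O[C@@H]([C@@H]3[C@H]2C(C)=CC[C@@H]3[C@@H](C)COS(=O)(=O)C(F)(F)F)[C@@]1(C)O
F16 | step 29 | 13-deoxo tetracycle | CCCC(=O)O[C@@H]1C/C=C(/C)C[C@@H]2O[C@H]3[C@@H]4[C@H]2C(C)=CC[C@@H]4[C@@H](C)CO[C@@]13C
A1 | alternative 1 | oxonene triene with silyloxy diene on C6 and Z enoate on C8 | COc1ccc(cc1)CO[C@@H]1C/C=C(/C)C[C@@H](/C=C(\C)/C=C/O[Si](C)(C)C(C)(C)C)O[C@@H](/C=C\C(=O)OC)[C@@]1(C)O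
A2 | alternative 1 | tricyclic Diels–Alder adduct with C13 silyl ether and C14 methyl ester | COc1ccc(cc1)CO[C@@H]1C/C=C(/C)C[C@@H]2O[C@@H]([C@@H]3[C@H]2C(C)=C[C@H](O[Si](C)(C)C(C)(C)C)[C@@H]3C(=O)OC)[C@@]1(C)O
A3 | alternative 2 | tricyclic dione with C16 cyclohexanone | CC1(OCCO1)C[C@@H]2O[C@H]3[C@@H]4[C@H]2C(C)=CC(=O)[C@@H]4[C@@H](C)C(=O)[C@@]3(C)CO[Si](c5ccccc5)(c5ccccc5)C(C)(C)C
A4 | alternative 2 | seven-membered lactone | CC1(OCCO1)C[C@@H]2O[C@H]3[C@@H]4[C@H]2C(C)=CC(=O)[C@@H]4[C@@H](C)C(=O)O[C@@]3(C)CO[Si](c5ccccc5)(c5ccccc5)C(C)(C)C
A5 | alternative 3 | (S)-5-(tert-butyldiphenylsilyloxymethyl)furan-2(5H)-one | O=C1C=C[C@@H](CO[Si](c2ccccc2)(c2ccccc2)C(C)(C)C)O1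
A6 | alternative 3 | 2-silyloxy diene with the C15 side chain | C/C=C/C(O[Si](C)(C)C(C)(C)C)=C/[C@@H](C)COCc1ccc(OC)cc1
A7 | alternative 3 | cis-fused bicyclic lactone silyl enol ether | O=C1O[C@H](CO[Si](c3ccccc3)(c3ccccc3)C(C)(C)C)[C@@H]2[C@H]1[C@H](C)C=C(O[Si](C)(C)C(C)(C)C)[C@@H]2[C@@H](C)COCc1ccc(OC)cc1
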